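If each L made costs one J, then J spent equals L made, and where J is charged below G, J is the limiting reagent. L then stops at the charge of J, which in percent of the G charged is 45.5% in cedar and 18.2% in larch. This ratio of charges is the ceiling.

| flask | G | J | X | remark | time |
|---|---|---|---|---|---|
| dusk | 0.33 M | 0.455 M | 0.53 mM | run made earlier |  |
| ash | 0.30 M | 0.455 M | 0.53 mM |  | 10 h |
| cedar | 1.0 M | 0.455 M | 0.53 mM |  | 10 h |
| larch | 2.5 M | 0.455 M | 0.53 mM |  | 10 h |

dusk run (percent of the G charged)

| time / h | L / % | G / % |
|---|---|---|
| 0.250 | 6.0 | 93.9 |
| 0.833 | 19.1 | 80.7 |
| 1.33 | 30.6 | 69.6 |
| 2.00 | 43.5 | 56.3 |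
| 3.00 | 61.6 | 37.9 |
| 4.00 | 75.9 | 23.4 |
| 5.00 | 87.4 | 13.4 |

(each reading ± 0.3 percentage points)

- the numbers in the tables scatter with a standard deviation of 0.3 percentage points
- "hardly changes" means that all values lie within two and a half points (for a concentration: within two and a half percent of the largest)

- amount of L at the end, in percent of the G charged for ash, cedar, larch, in this order
- how that number moves from the first to the last of them (falls all the way / hardly changes / falls, then rises / rises, then falls / rises all the way)

Two chemists read these runs differently, and dusk cannot test J directly, since G was charged below it there.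

The first chemist holds that X works at a steady pace. L reached 61.6% of 0.33 M by 3.00 h, a reading of 0.0678 M/h, and over 10 h that pace makes 0.678 M. So this chemist expects 67.8% in cedar and 27.1% in larch, with ash complete, as its charge of G is smaller than that amount.

The second chemist made the forecast and holds to the ceiling: 99.7%, 45.5% and 18.2%, so the number falls all the way, perhaps “slightly less if the rate slows at low J”.

My own reckoning sides with the ceiling. At the first chemist's pace, the charge of J lasts 6.71 h, less than the 10 h allowed, so in cedar and larch the pace cannot go on to the end. The forecast differs in its figures, taking about 0.1 M/h and about 5 h, but it reaches the same stop.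

The flask gives 100%, 44.8% and 18.0%, so the number falls all the way, and the forecast stands. The first chemist's total comes close at 5.00 h, where cedar has 34.7% L and the pace gives 33.9%, but this is a meeting of totals and not a steady rate: from then to 10.0 h cedar adds 10 percentage points, less than it made before.

    Z → X + L (k = 0.240 /s)
    G + X ⇌ D (K = 37.0 /M, k = 1.00 /M/s)
    J + D ⇌ Q (K = 3.90 /M, k = 5.30 /M/s)
    Q → Z (k = 0.0990 /s)

In cedar, J went over the first 5.00 h at an average rate that would spend its charge in 6.54 h, less than 10 h, and at the end 1.54% of its charge stands unspent, so the ceiling less that part is 44.8%, against 44.8% found. In larch, 1.20% of the charge of J stands unspent at the end, and the same reckoning from 18.2% gives 18.0%, against 18.0% found.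

The readings come from a simulation with made-up constants; scatter was added.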